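The rate constants are assumed; the run is a simulation.

Start with the easy step: in summer catalyst intermediate A takes up partner at 1.24 s⁻¹, slower than free catalyst takes up substrate at 35.5 s⁻¹.

    substrate + free catalyst → catalyst intermediate A (k1 = 710 M⁻¹ s⁻¹)
    partner + catalyst intermediate A → catalyst intermediate B (k2 = 13 M⁻¹ s⁻¹)
    catalyst intermediate B ⇌ by-product + catalyst intermediate C (K3 = 0.086 M, k3 = 610 s⁻¹)
    catalyst intermediate C → free catalyst + target (k4 = 4.8 s⁻¹)
    free catalyst + target → free catalyst + over-reaction product (k5 = 100 M⁻¹ s⁻¹)

| flask | substrate | partner | free catalyst | time |
|---|---|---|---|---|
| summer | 0.050 M | 0.0950 M | 0.50 mM | 3.0 min |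
| midnight | 0.10 M | 0.0950 M | 0.50 mM | 3.0 min |
| dusk | 0.20 M | 0.0950 M | 0.50 mM | 3.0 min |
| autumn | 0.40 M | 0.0950 M | 0.50 mM | 3.0 min |

1. amount of target at the end, in percent of the substrate charged for summer, midnight, dusk, autumn, in this order
2. how the row runs (rises, then falls / falls all the way / hardly changes / falls, then rises / rises all the way)

- "hardly changes" means that all values lie within two and a half points (for a concentration: within two and a half percent of the largest)
- run time (summer): 3.0 min

My reckoning: while substrate lasts, I put the catalyst in catalyst intermediate A, the resting state, since its exit is slower. Partner then decays pseudo-first-order. Its lifetime τ, one over the step-two constant times the catalyst charge, is 154 s. From τ I get the run output X, the partner turned over in the run if the whole catalyst charge waits there: X = 0.0655 M.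

X lies below the charges of midnight, dusk and autumn. So I expect 65.5%, 32.8% and 16.4% there. In summer the charge of 0.050 M is less than X, so I expect substrate to be used up. Free catalyst then attacks target with a lifetime of 20.0 s, shorter than the run. I commit to no summer figure, but I expect a row that rises, then falls.

The forecast gives 17%, 53.5%, 28.4% and 14.4%, with the shape "rises, then falls", holding that “the percentage therefore roughly halves with each doubling”. At midnight its figure is lower than mine.

The simulation gives 17.6%, 54.0%, 28.4% and 14.4%, so the row rises, then falls.

The row turns at 0.064 M, close to X, and the summer charge of 0.050 M lies below that turn. Midnight ends with 0.0580 M of by-product, less than X. Autumn ends with 0.0584 M of by-product, and X over its charge gives 16.4% against 14.4% of target. In summer at 0.998 min, catalyst intermediate C falls back 36 times faster than it goes on.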